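**Plan**

Locants used here: C1 = ring carbon bearing =CH2; C2, C3 = the two ring CH2 next to it; C4 = O–CH bridgehead; C5 = the other O–CH; C6 = CH2; C7 = ring-fusion C(CH3); C8 = CHBr; C9, C10 = CH2; C11 = C(CH3)OH; C12 = ring-fusion CH; C13 = CH2; C14 = spiro bridgehead carbon; C15 = C(CH3)2. Ring A = C7–C12, ring B = C5, C6, C7, C12, C13, C14, ring C = oxolane (O, C4, C15, C14, C5), ring D = C1, C2, C3, C4, C15, C14.
Retrosynthesis: C1=CH2 from a C1 ketone (Wittig), the C11 carbinol from a C11 ketone (Grignard), C2–C3 from an enone; ring D is then cut at C2–C3 and C14–C15 and ring C at O–C4, which gives hydroxy methyl ketone 18 and 2-bromo-3-methylbut-2-enal 21.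
Enabling feature: in ring D the carbinol carbon C4 lies between C3 and C15 and the methylidene carbon C1 between C2 and C14. With C1 as a ketone, C14 and C2 are its two enolisable carbons, while C15 and C3 are the β-carbon and the carbonyl carbon of an enal whose α-bromine lets the C5 oxygen close ring C. This is a Robinson-type (3+3) Michael–aldol annulation.
Forward order: ring A by enantiospecific bromonium cyclisation of a keto ester made from a Sharpless epoxide, ring B by carbonyl-ene cyclisation, rings D and C in the key step.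
Stereochemistry: C7 and C8 from the epoxide of step 2 (two anti openings), C12 by equilibration, C5 and the C14–H by the chair ene transition state, quaternary C14 and C4 in the key step, C11 by equatorial Grignard attack.

Key step: step 14

Assumption: 1, 6, 11 and 19 are purchased (1 is otherwise one silylation from but-3-yn-1-ol); 21 is prepared in step 13.

**Step 1**
Reactants: 1 tert-butyl(but-3-yn-1-yloxy)diphenylsilane
Product: 3 (E)-5-[(tert-butyldiphenylsilyl)oxy]-3-methylpent-2-en-1-ol, via alkenylalane 2 (not isolated)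
Conditions: Me3Al, Cp2ZrCl2 (0.2 equiv), CH2Cl2, 0 °C to rt; then n-BuLi, (CH2O)n, THF, -78 °C to rt
Reagents that add atoms: trimethylaluminium C[Al](C)C; formaldehyde (as paraformaldehyde) C=O
Why: Zirconium-catalysed carboalumination adds CH3 and Al syn across the terminal alkyne, and hydroxymethylation of the alkenyl aluminate with retention should give the E allylic alcohol with CH3 cis to CH2OH.

**Step 2**
Reactants: 3 (E)-5-[(tert-butyldiphenylsilyl)oxy]-3-methylpent-2-en-1-ol
Product: 4 [(2R,3R)-3-{2-[(tert-butyldiphenylsilyl)oxy]ethyl}-3-methyloxiran-2-yl]methanol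
Conditions: Ti(OiPr)4 (10 mol %), D-(-)-diethyl tartrate (12 mol %), t-BuOOH, 4 Å MS, CH2Cl2, -20 °C
Reagents that add atoms: tert-butyl hydroperoxide CC(C)(C)OO
Why: Sharpless asymmetric epoxidation of a geraniol-type allylic alcohol; the D-(-)-tartrate should give the (2R,3R) epoxide, which fixes C7 and C8 of the target.

**Step 3**
Reactants: 4 [(2R,3R)-3-{2-[(tert-butyldiphenylsilyl)oxy]ethyl}-3-methyloxiran-2-yl]methanol
Product: 5 (2S,3R)-2-(bromomethyl)-3-{2-[(tert-butyldiphenylsilyl)oxy]ethyl}-3-methyloxirane (oxirane carbons unchanged in space)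
Conditions: CBr4, PPh3, CH2Cl2, -20 °C to 0 °C
Reagents that add atoms: carbon tetrabromide BrC(Br)(Br)Br
Why: Appel bromination of the primary alcohol under neutral conditions should leave the trisubstituted epoxide intact.

**Step 4**
Reactants: 5 (2S,3R)-2-(bromomethyl)-3-{2-[(tert-butyldiphenylsilyl)oxy]ethyl}-3-methyloxirane, 6 methyl 3-oxobutanoate
Product: 8 methyl 5-[(2R,3R)-3-{2-[(tert-butyldiphenylsilyl)oxy]ethyl}-3-methyloxiran-2-yl]-3-oxopentanoate, via acetoacetate dianion 7 (not isolated)
Conditions: 6, NaH then n-BuLi, THF, 0 °C; 5, -78 °C to 0 °C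
Reagents that add atoms: none
Why: γ-Alkylation of the acetoacetate dianion by SN2 at the primary bromide; both oxirane carbons are hindered and should be spared.

**Step 5**
Reactants: 8 methyl 5-[(2R,3R)-3-{2-[(tert-butyldiphenylsilyl)oxy]ethyl}-3-methyloxiran-2-yl]-3-oxopentanoate
Product: 9 methyl (6S,7R)-6-bromo-9-[(tert-butyldiphenylsilyl)oxy]-7-hydroxy-7-methyl-3-oxononanoate
Conditions: Li2NiBr4, THF, 0 °C
Reagents that add atoms: dilithium tetrabromonickelate [Li+].[Li+].[Ni+2].[Br-].[Br-].[Br-].[Br-]
Why: SN2 opening of the epoxide by bromide at the less substituted carbon C8 with inversion should give the anti bromohydrin with the tertiary alcohol at C7.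

**Step 6**
Reactants: 9 methyl (6S,7R)-6-bromo-9-[(tert-butyldiphenylsilyl)oxy]-7-hydroxy-7-methyl-3-oxononanoate
Product: 10 methyl (1S,2S,3S)-3-bromo-2-{2-[(tert-butyldiphenylsilyl)oxy]ethyl}-2-methyl-6-oxocyclohexane-1-carboxylate (ring A; Br equatorial, 2-methyl axial and cis to Br, ester equatorial)
Conditions: TfOH (10 mol %), (CF3)2CHOH, 0 °C, high dilution
Reagents that add atoms: none
Why: Bromonium-ion cyclisation: ionisation of the tertiary alcohol with anchimeric help from bromine gives the enantiopure bromonium ion, which the keto ester enol carbon C12 opens at C7 anti to bromine (six-membered ring), and C12 then equilibrates to the equatorial ester.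

**Step 7**
Reactants: 10 bromo keto ester (ring A), 11 1-bromo-3-methylbut-2-ene
Product: 12 methyl 3-bromo-2-{2-[(tert-butyldiphenylsilyl)oxy]ethyl}-2-methyl-1-(3-methylbut-2-enyl)-6-oxocyclohexane-1-carboxylate (prenyl expected anti to the axial 2-methyl; this centre is reset in step 8)
Conditions: Cs2CO3, DMF, rt
Reagents that add atoms: none
Why: C-Alkylation of the β-keto ester enolate with an allylic bromide.

**Step 8**
Reactants: 12 prenylated bromo keto ester
Product: 13 4-bromo-3-{2-[(tert-butyldiphenylsilyl)oxy]ethyl}-3-methyl-2-(3-methylbut-2-enyl)cyclohexan-1-one (C12–H trans to the C7 methyl, prenyl equatorial)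
Conditions: LiCl, H2O, DMSO, 150 °C
Reagents that add atoms: none
Why: Krapcho dealkoxycarbonylation; the epimerisable C12 should settle with the prenyl group equatorial, the arrangement needed for a trans ring fusion.

**Step 9**
Reactants: 13 silyl ether ketone
Product: 14 4-bromo-3-(2-hydroxyethyl)-3-methyl-2-(3-methylbut-2-enyl)cyclohexan-1-one
Conditions: Bu4NF, THF, 0 °C to rt
Reagents that add atoms: none
Why: Fluoride cleavage of the silyl ether; the equatorial neopentyl bromide has no anti-periplanar hydrogen and should survive.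

**Step 10**
Reactants: 14 hydroxy ketone
Product: 15 2-[6-bromo-1-methyl-2-(3-methylbut-2-enyl)-3-oxocyclohexyl]acetaldehyde
Conditions: Dess–Martin periodinane, CH2Cl2, rt
Reagents that add atoms: none
Why: Dess–Martin oxidation of the primary alcohol to the aldehyde under neutral conditions.

**Step 11**
Reactants: 15 keto aldehyde
Product: 16 trans-fused decalin hydroxy ketone (ring B closed; 5-OH equatorial, 14-isopropenyl equatorial and trans to it, C11 ketone, 8-Br)
Conditions: ZnBr2, CH2Cl2, 0 °C
Reagents that add atoms: none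
Why: Lewis-acid carbonyl-ene cyclisation of the citronellal-to-isopulegol type; the chair transition state places the C5 oxygen and the new isopropenyl group equatorial and gives the trans-decalin.

**Step 12**
Reactants: 16 decalin hydroxy ketone
Product: 18 14-acetyl decalin hydroxy ketone (5-OH equatorial, 14-acetyl equatorial, C11 ketone), via ozonide 17 (not isolated)
Conditions: O3, CH2Cl2, -78 °C; then Me2S
Reagents that add atoms: ozone [O-][O+]=O
Why: Ozonolysis of the only alkene turns the isopropenyl group into the methyl ketone, which makes C14 and C2 enolisable.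

**Step 13**
Reactants: 19 3-methylbut-2-enal
Product: 21 2-bromo-3-methylbut-2-enal, via dibromo aldehyde 20 (not isolated)
Conditions: Br2, CH2Cl2, 0 °C; then Et3N
Reagents that add atoms: bromine BrBr
Why: Bromine addition followed by dehydrobromination is the standard route to α-bromo enals.

**Step 14**
Reactants: 18 14-acetyl decalin hydroxy ketone, 21 2-bromo-3-methylbut-2-enal
Product: 24 bridged enone dione (rings C and D closed; C1 ketone, C2=C3, C11 ketone), via Michael adduct 22 (not isolated), via bromo enone 23 (not isolated)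
Conditions: TsOH·H2O (0.2 equiv), toluene, 70 °C; then iPr2NEt, 70 °C (same flask)
Reagents that add atoms: none
Why: Proposed new method: acid catalysis should let the C5 hydroxyl of 18 add reversibly to the aldehyde of 21 (hemiacetal), so that the thermodynamic enol of the methyl ketone (enolised towards C14) attacks the β-carbon C15 through a six-membered transition state, a Michael addition that gives 22 and forms C14–C15. The methyl ketone then condenses with the aldehyde (aldol condensation, 6-(enolexo)-exo-trig) to close ring D at C2–C3 as the enone 23, and after the base is added the C5 oxygen displaces the allylic bromide at C4 (5-exo-tet) to close ring C. The closest known reaction types are the acid-catalysed Robinson-type Michael–aldol annulation of a ketone at its more substituted α-carbon with an enal and the Michael-initiated ring closure of α-bromo enals. C14 is set in the Michael step, where the fully substituted C15 should enter equatorially on ring B, trans to the equatorial C5–O bond, because the tethered chair-like array is trans-fused and an axial quaternary carbon is avoided; C4 can epimerise by bromide exchange at the allylic bromide and only the epimer with bromine anti to the attacking oxygen can close, so both epimers are funnelled into the one bridgehead configuration. The step needs C14 rather than C2, C10 or C12 to react and 1,4- rather than 1,2-addition: the hemiacetal tether puts only C14 within reach of C15, the competing carbonyl additions are reversible, and the dehydration and etherification are not. The equatorial C5–O bond lies in the nodal plane of the C14 enol, which should protect the β-hydroxy ketone from elimination.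

**Step 15**
Reactants: 24 bridged enone dione
Product: 25 bridged saturated diketone (C1 and C11 ketones)
Conditions: [(Ph3P)CuH]6 (0.4 equiv), benzene, rt; aq. NH4Cl
Reagents that add atoms: none
Why: Conjugate reduction of the enone by the phosphine copper hydride should leave the isolated ketone and the alkyl bromide untouched.

**Step 16**
Reactants: 25 bridged saturated diketone
Product: 26 C11 tertiary alcohol, C1 ketone (11-OH axial and cis to the C7 methyl, 11-CH3 equatorial)
Conditions: MeMgBr, CeCl3, THF, -78 °C
Reagents that add atoms: methylmagnesium bromide C[Mg]Br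
Why: Cerium-mediated Grignard addition should occur at the less hindered C11 ketone (C1 is flanked by the quaternary C14), from the equatorial side away from the axial C7 methyl, which gives the axial alcohol.

**Step 17**
Reactants: 26 hydroxy ketone
Product: 27 target, CNP0412361.2
Conditions: Ph3PCH3Br, KOtBu (excess), toluene, 80 °C
Reagents that add atoms: methylenetriphenylphosphorane C=P(c1ccccc1)(c1ccccc1)c1ccccc1
Why: Wittig methylenation of the hindered C1 ketone with salt-free ylide in excess (the tertiary alkoxide is inert) installs the exocyclic methylidene.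

**Compound list**

1 | tert-butyl(but-3-yn-1-yloxy)diphenylsilane | C#CCCO[Si](c1ccccc1)(c1ccccc1)C(C)(C)C | starting material
2 | (E)-alkenyl(dimethyl)alane from 1 (Al cis to the new methyl) | C[Al](C)/C=C(\C)CCO[Si](c1ccccc1)(c1ccccc1)C(C)(C)C | intermediate
3 | (E)-5-[(tert-butyldiphenylsilyl)oxy]-3-methylpent-2-en-1-ol | OC/C=C(\C)CCO[Si](c1ccccc1)(c1ccccc1)C(C)(C)C | intermediate
4 | [(2R,3R)-3-{2-[(tert-butyldiphenylsilyl)oxy]ethyl}-3-methyloxiran-2-yl]methanol | OC[C@H]1O[C@]1(C)CCO[Si](c2ccccc2)(c2ccccc2)C(C)(C)C | intermediate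
5 | (2S,3R)-2-(bromomethyl)-3-{2-[(tert-butyldiphenylsilyl)oxy]ethyl}-3-methyloxirane | BrC[C@H]1O[C@]1(C)CCO[Si](c2ccccc2)(c2ccccc2)C(C)(C)C | intermediate
6 | methyl 3-oxobutanoate | CC(=O)CC(=O)OC | starting material
7 | sodium lithium dianion of methyl 3-oxobutanoate | [Na+].[Li+].C=C([O-])C=C([O-])OC | intermediate
8 | methyl 5-[(2R,3R)-3-{2-[(tert-butyldiphenylsilyl)oxy]ethyl}-3-methyloxiran-2-yl]-3-oxopentanoate | COC(=O)CC(=O)CC[C@H]1O[C@]1(C)CCO[Si](c2ccccc2)(c2ccccc2)C(C)(C)C | intermediate
9 | methyl (6S,7R)-6-bromo-9-[(tert-butyldiphenylsilyl)oxy]-7-hydroxy-7-methyl-3-oxononanoate | COC(=O)CC(=O)CC[C@H](Br)[C@@](O)(C)CCO[Si](c1ccccc1)(c1ccccc1)C(C)(C)C | intermediate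
10 | methyl (1S,2S,3S)-3-bromo-2-{2-[(tert-butyldiphenylsilyl)oxy]ethyl}-2-methyl-6-oxocyclohexane-1-carboxylate | CC(C)(C)[Si](c1ccccc1)(c1ccccc1)OCC[C@]2(C)[C@@H](Br)CCC(=O)[C@H]2C(=O)OC | intermediate
11 | 1-bromo-3-methylbut-2-ene | CC(C)=CCBr | starting material
12 | 1-prenyl derivative of 10 (prenyl anti to the 2-methyl) | CC(C)(C)[Si](c1ccccc1)(c1ccccc1)OCC[C@]2(C)[C@@H](Br)CCC(=O)[C@@]2(CC=C(C)C)C(=O)OC | intermediate
13 | 4-bromo-3-{2-[(tert-butyldiphenylsilyl)oxy]ethyl}-3-methyl-2-(3-methylbut-2-enyl)cyclohexan-1-one (prenyl equatorial, trans H/CH3 at C12/C7) | CC(C)(C)[Si](c1ccccc1)(c1ccccc1)OCC[C@]2(C)[C@@H](Br)CCC(=O)[C@H]2CC=C(C)C | intermediate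
14 | 4-bromo-3-(2-hydroxyethyl)-3-methyl-2-(3-methylbut-2-enyl)cyclohexan-1-one | OCC[C@]1(C)[C@@H](Br)CCC(=O)[C@H]1CC=C(C)C | intermediate
15 | 2-[6-bromo-1-methyl-2-(3-methylbut-2-enyl)-3-oxocyclohexyl]acetaldehyde | O=CC[C@]1(C)[C@@H](Br)CCC(=O)[C@H]1CC=C(C)C | intermediate
16 | trans-decalin hydroxy ketone (5-OH and 14-isopropenyl equatorial, C11 ketone, 8-Br equatorial) | O[C@@H]1C[C@]2(C)[C@@H](Br)CCC(=O)[C@H]2C[C@H]1C(C)=C | intermediate
17 | secondary ozonide of 16 | O[C@@H]1C[C@]2(C)[C@@H](Br)CCC(=O)[C@H]2C[C@H]1C3(C)OCOO3 | intermediate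
18 | 14-acetyl trans-decalin hydroxy ketone | O[C@@H]1C[C@]2(C)[C@@H](Br)CCC(=O)[C@H]2C[C@H]1C(C)=O | intermediate
19 | 3-methylbut-2-enal | CC(C)=CC=O | starting material
20 | 2,3-dibromo-3-methylbutanal | CC(C)(Br)C(Br)C=O | intermediate
21 | 2-bromo-3-methylbut-2-enal | CC(C)=C(Br)C=O | intermediate
22 | Michael adduct (C14 quaternary: acetyl axial, C15 equatorial; 4-bromo aldehyde, both C4 epimers) | O[C@@H]1C[C@]2(C)[C@@H](Br)CCC(=O)[C@H]2C[C@@]1(C(C)=O)C(C)(C)C(Br)C=O | intermediate
23 | spiro 4-bromo-cyclohex-2-enone (ring D closed, C4 epimers) | O[C@@H]1C[C@]2(C)[C@@H](Br)CCC(=O)[C@H]2C[C@]13C(=O)C=CC(Br)C3(C)C | intermediate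
24 | bridged enone dione (6-oxabicyclo[3.2.1]oct-3-en-2-one fused to the decalone) | O=C1C=C[C@@H]2O[C@@H]3C[C@]4(C)[C@@H](Br)CCC(=O)[C@H]4C[C@]13C2(C)C | intermediate
25 | bridged saturated diketone | O=C1CC[C@@H]2O[C@@H]3C[C@]4(C)[C@@H](Br)CCC(=O)[C@H]4C[C@]13C2(C)C | intermediate
26 | C11 tertiary alcohol, C1 ketone | O=C1CC[C@@H]2O[C@@H]3C[C@]4(C)[C@@H](Br)CC[C@@](C)(O)[C@H]4C[C@]13C2(C)C | intermediate
27 | target, CNP0412361.2 | C=C1CC[C@@H]2O[C@@H]3C[C@]4(C)[C@@H](Br)CC[C@@](C)(O)[C@H]4C[C@]13C2(C)C | target

**Totals**

Total steps: 17. Longest linear sequence: 16 (steps 1–12 and 14–17; step 13 prepares the enal).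

**Steps most likely to fail**

1. Step 14 (proposed new method). The conjugate addition at the fully substituted enol carbon C14 may be outrun by reversible carbonyl additions, by loss of the hydroxyl from the β-hydroxy ketone, or by decomposition of the bromo-enal. Fallback, from 18 back to 24: the C5 hydroxyl of 18 is acylated with 2-bromo-3-methylbut-2-enoyl chloride (pyridine, DMAP) to the bromo-enoate ester F1, so that the carboxyl carbon becomes C3 and the conjugate addition becomes intramolecular. KOtBu in THF/t-BuOH should give the bromo δ-lactone F2 by Michael addition of the C14 enolate to C15. Under the same base a Claisen-type acyl transfer from C2 to the lactone carbonyl, followed by O-alkylation of the freed C5 alkoxide at the α-bromo ketone carbon C4, should give the bridged 1,3-diketone F3. Its enol triflate F4 (Tf2O, 2,6-di-tert-butylpyridine; the C3 oxygen is the less hindered) is reduced with Pd(OAc)2, PPh3, HCO2H and Bu3N to 24.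

2. Step 6. The bromonium ion may be captured by the enol oxygen instead of carbon, and enantiopurity may erode through intermolecular bromonium transfer under acid. Fallback, from 9 back to 10: 9 is converted with SOCl2 and 2,6-lutidine into the tertiary chloride F5 (retention through the bromonium ion). F5 is ionised without added acid by solvolysis in buffered (CF3)2CHOH at high dilution, which should give 10.

3. Step 16. The Grignard reagent may also add to the C1 ketone, or the facial selectivity at C11 may be poor. Fallback, from 24 back to 26: 1,4-hydrosilylation of the enone 24 (Et3SiH, RhCl(PPh3)3 cat.) gives the triethylsilyl enol ether F6, in which C1 is masked. MeMgBr/CeCl3 then adds only at C11 to give the hydroxy silyl enol ether F7, and Bu4NF releases the C1 ketone 26. This sequence also replaces step 15.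

**Further compounds**

F1 | step 14 | bromo-enoate ester of 18 | CC(C)=C(Br)C(=O)O[C@@H]1C[C@]2(C)[C@@H](Br)CCC(=O)[C@H]2C[C@H]1C(C)=O
F2 | step 14 | bromo δ-lactone | O=C1O[C@@H]2C[C@]3(C)[C@@H](Br)CCC(=O)[C@H]3C[C@@]2(C(C)=O)C(C)(C)C1Br
F3 | step 14 | bridged 1,3-diketone | O=C1CC(=O)[C@@H]2O[C@@H]3C[C@]4(C)[C@@H](Br)CCC(=O)[C@H]4C[C@]13C2(C)C
F4 | step 14 | enol triflate of F3 | O=C1C=C(OS(=O)(=O)C(F)(F)F)[C@@H]2O[C@@H]3C[C@]4(C)[C@@H](Br)CCC(=O)[C@H]4C[C@]13C2(C)C
F5 | step 6 | tertiary chloride (bromochloride) | COC(=O)CC(=O)CC[C@H](Br)[C@@](Cl)(C)CCO[Si](c1ccccc1)(c1ccccc1)C(C)(C)C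
F6 | step 16 | triethylsilyl enol ether | CC[Si](CC)(CC)OC1=CC[C@@H]2O[C@@H]3C[C@]4(C)[C@@H](Br)CCC(=O)[C@H]4C[C@]13C2(C)C
F7 | step 16 | hydroxy silyl enol ether | CC[Si](CC)(CC)OC1=CC[C@@H]2O[C@@H]3C[C@]4(C)[C@@H](Br)CC[C@@](C)(O)[C@H]4C[C@]13C2(C)C
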